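A bending curve tempts one to read the bend as the road to a plateau, yet a bend alone does not tell what later happens to the target already made.

| flask | starting material | partner | time |
|---|---|---|---|
| Thursday's | 0.150 M | 0.375 M |  |
| Friday's | 0.0750 M | 0.300 M |  |
| Wednesday's | 0.150 M | 0.560 M |  |
| Sunday's | 0.0750 M | 0.375 M |  |
| Tuesday's | 0.150 M | 0.375 M | 14 min |

- Thursday's run (time / min: [target] / M): 0.31: 9 × 10⁻⁴; 0.93: 0.0062; 1.8: 0.0144; 2.8: 0.0239; 4.0: 0.0322; 5.4: 0.0384; 6.9: 0.0453
- Friday's run (time / min: [target] / M): 0.31: 0.0011; 0.93: 0.0029; 1.8: 0.0095; 2.8: 0.0127; 4.0: 0.0172; 5.4: 0.0186; 6.9: 0.0238
- Wednesday's run (time / min: [target] / M): 0.31: 0.0016; 0.93: 0.0055; 1.8: 0.0147; 2.8: 0.0214; 4.0: 0.0300; 5.4: 0.0349; 6.9: 0.0389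
- Sunday's run (time / min: [target] / M): 0.31: 6 × 10⁻⁴; 0.93: 0.0036; 1.8: 0.0080; 2.8: 0.0123; 4.0: 0.0160; 5.4: 0.0197; 6.9: 0.0207

(standard deviation of a reading: 8 × 10⁻⁴ M)

- Overall: starting material + partner -> target.
- Constant volume, constant temperature.
- A reading of a species includes what of it is bound.
- "The second partner" is partner.
- An order is taken over about fifteen percent of the charge, up and down.

- order of the initial rate in [partner], near the charge of the Thursday's run, the rate being that where two percent of its starting material are target
- order of the initial rate in [starting material], near the charge of the Thursday's run, the rate being that where two percent of its starting material are target (one fixed amount of target, the same in the runs compared)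
- target in the Tuesday's run at 14 min, as a share of the starting material charged

Two of us dispute Tuesday's flask, which has Thursday's charge and runs twice as long as the last reading.

The first chemist says the making fades and whatever is made stays. On Thursday's run the mean slope falls from 0.00947 M min⁻¹ to 0.00452 M min⁻¹ in later readings, a fading of 0.206 min⁻¹. Adding that tail to the last reading gives 38.5 % of the charge.

The second chemist, whose reckoning I commit to, says target may be lost as well. She replaces the curve by its mean: the share of charge turned to target, divided by the time since the lag of 0.275 min on Thursday's run. If making and loss share one first-order constant, this mean rate decays exponentially, and its decay constant is the fading constant of the mean rate.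

Thursday's and Sunday's runs have the same partner charge, so she averages their shares: 16.2 % at 2.8 min and 28.9 % at 6.9 min. The mean rates are 0.0640 min⁻¹ and 0.0436 min⁻¹, so the constant reads 0.0936 min⁻¹.

This curve tops at the lag plus the inverse constant, 11.0 min, earlier than 14 min. She then reckons Tuesday's flask at 30.8 %. Dropping the lag gives 33.5 %, which shows how far this one estimate leans on the lag.

For the orders she uses early slopes at matched time: −0.267 in partner and 1.02 in starting material.

The forecast gives 37 %, with orders 0 in partner and 0.8 in starting material, on the ground that “The slowdown therefore follows time rather than product amount”.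

The flask gives 25.2 % on Tuesday's run, with orders 0.074 and 0.67; that is 0.0378 M, less than Thursday's last reading of 0.0453 M.

    starting material → intermediate (0.2718 min⁻¹)
    intermediate + partner → target (3.828 M⁻¹ min⁻¹)
    intermediate → side product (0.1440 min⁻¹)
    starting material + partner ⇌ idle substrate-reagent adduct, settled at all times (4.280 M⁻¹)
    target → decomposed product (0.1416 min⁻¹)

The step that goes with this is target → decomposed product. At 1.8 min on Thursday's run it removes 0.00204 M min⁻¹, which is 21.5 % of the net slope 0.00947 M min⁻¹, so target is already being lost there, and the first chemist's view serves on that early stretch as an approximation. Tuesday's result puts the fading constant between 6.9 min and 14 min at 0.122 min⁻¹, which places the top at 8.47 min. On Wednesday's run the early constant reads 0.0895 min⁻¹.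

The data are calculated for substances that don't exist.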